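## Retrosynthetic overview

1. Feature: in ring B the C3 hydroxyl is cis to C7 of ring A (across C3···C6) and anti to C2–Br. This is the imprint of a C7–O–C3 bridge (2-oxabicyclo[2.2.2]octane, as in 1,8-cineole) that has been opened again at C7.
2. Target 21 ⇐ acetate 20 ⇐ bridged ether 19 (acylative C7–O cleavage with loss of H-8) ⇐ carbinol 18 by bromoetherification (C3–O and C2–Br).
3. 18 ⇐ spiro ketone 16 (methyl addition at C7) ⇐ allylsilane 15 (protodesilylation with allylic shift) ⇐ Diels–Alder of exo-methylene ketone 8 with 1-silyl diene 14 (ring B, C6).
4. 8 ⇐ bromo keto ester 4 (enantioselective bromonium cyclisation: ring A, C10) ⇐ prenylated allyl acetoacetate 3; diene 14 from 3-(trimethylsilyl)propargyl alcohol 9.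
5. Ring order: ring A, then ring B at spiro C6, then the temporary oxa-bridge (step 10), which step 11 opens again.

Key step: step 10

Numbering used (chamigrane): ring B is C1–C5 plus spiro C6; ring A is C6–C11; C12/C13 are the methyls on C11, C14 the methyl on C7, C15 the methyl on C3.

Remark on the chemistry: the carbinol can bridge only as the 7S epimer, whose OH is anti to the C6–C11 bond (equatorial in the bromine-equatorial chair of ring A); C7 becomes trigonal again in step 11.

Remark on the chemistry: a new bond to trigonal C6 is assumed to form anti to the axial C11 methyl, that is trans to bromine, so ring B is assembled with C5 as the incoming carbon.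

Remark on the chemistry: free enolates of the γ-bromo ketone (1,3-elimination to a cyclopropane) and free alkoxides anti to C2–Br (epoxide closure) are avoided throughout.

## Route

Step 1
Reactants: 1 allyl acetoacetate; 2 prenyl bromide
Product: 3 allyl 7-methyl-3-oxooct-6-enoate
Conditions: NaH, THF, 0 °C; n-BuLi, 0 °C; then 2, 0 °C → rt; aq. NH4Cl
Reagents that add atoms: none
Why: γ-Alkylation of the acetoacetate dianion (Huckin–Weiler) with the allylic bromide occurs at the more basic terminal carbon; no stereocentre is formed.

Step 2
Reactants: 3 allyl 7-methyl-3-oxooct-6-enoate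
Product: 4 allyl (3S)-3-bromo-2,2-dimethyl-6-oxocyclohexane-1-carboxylate (keto/enol, C1 epimers)
Conditions: chiral BINOL-derived N-triflyl thiophosphoramide (10 mol %, the antipode that gives 3S), DBDMH (0.55 equiv), PhMe/CH2Cl2, −90 °C
Reagents that add atoms: 1,3-dibromo-5,5-dimethylhydantoin, CC1(C)N(Br)C(=O)N(Br)C1=O
Why: Proposed new method: a chiral Lewis base–Br+ complex formed from DBDMH should transfer bromine to one face of the prenyl olefin, and the hydrogen-bonded Z-enol of the β-keto ester should capture the tertiary terminus through C2 in a chair transition state with bromine equatorial (6-endo with respect to the bromonium), so that the catalyst sets the C–Br centre; the closest known reactions are the catalytic enantioselective bromonium cyclisation of homogeranylarenes with this catalyst class and the racemic brominative carbocyclisation of prenylated β-keto esters.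

Step 3
Reactants: 4 allyl (3S)-3-bromo-2,2-dimethyl-6-oxocyclohexane-1-carboxylate; 5 formaldehyde
Product: 8 (4S)-4-bromo-3,3-dimethyl-2-methylidenecyclohexan-1-one, via β-keto acid 6 (not isolated), via Mannich acid 7 (not isolated)
Conditions: Pd(PPh3)4 (2 mol %), morpholine (2.5 equiv), THF, 0 °C → rt; then 37% aq. 5, AcOH, rt → 45 °C
Reagents that add atoms: none
Why: Pd(0)-catalysed allyl transfer to morpholine unmasks the β-keto acid under neutral conditions, and its Mannich reaction with the formaldehyde-derived iminium followed by decarboxylative loss of the amine (decarboxylative Mannich methylenation of a β-keto acid) gives the exo-methylene ketone without a free ketone enolate; the C–Br centre is untouched.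

Step 4
Reactants: 9 3-(trimethylsilyl)prop-2-yn-1-ol; 10 methylmagnesium chloride
Product: 11 (E)-2-methyl-3-(trimethylsilyl)prop-2-en-1-ol
Conditions: 10 (3 equiv), CuI (10 mol %), THF, −10 °C → rt; aq. NH4Cl
Reagents that add atoms: none
Why: Copper-catalysed anti-carbomagnesiation of the propargylic alkoxide (Duboudin–Jousseaume type) puts methyl on C2 and magnesium on C3, held cis to CH2O in a five-membered chelate, so protonation gives the E olefin with silicon trans to CH2OH.

Step 5
Reactants: 11 (E)-2-methyl-3-(trimethylsilyl)prop-2-en-1-ol
Product: 12 (E)-2-methyl-3-(trimethylsilyl)prop-2-enal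
Conditions: activated MnO2, CH2Cl2, rt
Reagents that add atoms: none
Why: Allylic oxidation with MnO2 stops at the enal and leaves the vinylsilane and the olefin geometry unchanged.

Step 6
Reactants: 12 (E)-2-methyl-3-(trimethylsilyl)prop-2-enal; 13 methyltriphenylphosphonium bromide
Product: 14 (E)-trimethyl(2-methylbuta-1,3-dien-1-yl)silane
Conditions: 13, KHMDS, THF, 0 °C; then 12, 0 °C → rt
Reagents that add atoms: none
Why: Wittig methylenation of the non-enolisable enal gives the 1-silyl diene with silicon on the outside (E), the geometry needed for a reactive s-cis diene.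

Step 7
Reactants: 8 (4S)-4-bromo-3,3-dimethyl-2-methylidenecyclohexan-1-one; 14 (E)-trimethyl(2-methylbuta-1,3-dien-1-yl)silane
Product: 15 (6S,10S)-10-bromo-2-(trimethylsilyl)chamigr-3-en-7-one (C2 epimers)
Conditions: Me2AlCl (20 mol %), CH2Cl2, −78 → −30 °C
Reagents that add atoms: none
Why: In this Lewis acid-catalysed Diels–Alder reaction the 2-methyl group (para rule) and the 1-silyl group both send the silylated terminus to the exocyclic CH2, so the CH2= terminus bonds to C6, and it should do so anti to the axial C11 methyl of the bromine-equatorial half-chair (trans to Br), which makes C5 the axial ring-B carbon and the former exocyclic carbon C1 cis to bromine; isoprene would by the same facial course give the C6-epimeric series and is the reserve diene should the facial preference be the reverse.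

Step 8
Reactants: 15 (6S,10S)-10-bromo-2-(trimethylsilyl)chamigr-3-en-7-one
Product: 16 (6S,10S)-10-bromochamigr-2-en-7-one
Conditions: TsOH·H2O (20 mol %), wet CH2Cl2, 0 °C → rt
Reagents that add atoms: none
Why: Protodesilylation of the allylsilane (SE2′) protonates C4, and loss of silicon from the β-silyl C3 cation moves the double bond regiospecifically to C2=C3 on the C1 arm; the allylsilane is protonated much faster than the product olefin, so C6, which is defined only by the olefin position, is not scrambled.

Step 9
Reactants: 16 (6S,10S)-10-bromochamigr-2-en-7-one; 17 methyllithium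
Product: 18 (6S,7S,10S)-10-bromochamigr-2-en-7-ol
Conditions: anhydrous CeCl3 (1.5 equiv), 17 (1.4 equiv), THF, −78 °C; then 16, −78 °C; aq. NH4Cl
Reagents that add atoms: none
Why: Organocerium 1,2-addition (Imamoto reagent) to the hindered, enolisable ketone avoids the C8 enolate that would expel the γ-bromide; because the equatorial trajectory at C7 is flanked by the axial C5 methylene and the axial one by the axial C11 methyl, no strong facial preference can be counted on, both C7 epimers are expected, and the 7S epimer is separated by chromatography.

Step 10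
Reactants: 18 (6S,7S,10S)-10-bromochamigr-2-en-7-ol
Product: 19 (2R,3R,6S,7S,10S)-2,10-dibromo-3,7-epoxychamigrane
Conditions: NBS (1.05 equiv), NaHCO3, CH2Cl2, 0 °C, dark
Reagents that add atoms: N-bromosuccinimide, O=C1CCC(=O)N1Br
Why: NBS transfers Br+ reversibly to both faces of the C2=C3 olefin, and only the bromonium on the face away from C7 is opened by the C7 hydroxyl, which attacks the tertiary carbon C3 from the rear while succinimide takes up the proton (bromoetherification). The closest known reaction is the conversion of α-terpineol into 2-bromo-1,8-cineole. The new oxacycle O–C7–C6–C5–C4–C3 closes in the 6-exo mode with respect to the bromonium (C2 stays outside it) through a boat of ring B and completes the 2-oxabicyclo[2.2.2]octane. C3 is fixed by the tether, since an oxygen delivered from C7 must end cis to C7 across ring B, and C2 by the anti opening, which leaves bromine trans to the new C–O bond. The step needs attack at C3 and not C2 and a productive olefin face: the tertiary, cation-stabilising terminus secures the first and the reach of the tether the second, the unproductive bromonium simply reverting. Ring A carries no olefin, NaHCO3 removes traces of HBr that would catalyse bromine-free cyclisation, and the 7S carbinol already holds its OH anti to C6–C11 in the bromine-equatorial chair.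

Step 11
Reactants: 19 (2R,3R,6S,7S,10S)-2,10-dibromo-3,7-epoxychamigrane
Product: 20 (2R,3R,6R,10S)-2,10-dibromochamigr-7-en-3-yl acetate
Conditions: Ac2O (5 equiv), FeCl3 (10 mol %), CH2Cl2, −20 → 0 °C
Reagents that add atoms: acetic anhydride, CC(=O)OC(C)=O
Why: In this Lewis acid-mediated acylative ether cleavage (the 1,8-cineole → α-terpinyl acetate reaction type) the O-acetyl oxonium should ionise at C7, the tertiary terminus that has no β-bromine and loses the C7/C11 syn-diaxial methyl strain, and the cation should lose H-8 to give the trisubstituted ring olefin, while C3 keeps its oxygen and configuration.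

Step 12
Reactants: 20 (2R,3R,6R,10S)-2,10-dibromochamigr-7-en-3-yl acetate
Product: 21 (2R,3R,6R,10S)-2,10-dibromochamigr-7-en-3-ol (target)
Conditions: DIBAL-H (2.5 equiv), CH2Cl2, −78 °C; MeOH, then aq. Rochelle salt
Reagents that add atoms: none
Why: Reductive cleavage of the tertiary acetate with DIBAL-H at −78 °C frees the alcohol through an aluminium alkoxide that should not displace the anti C2 bromide (basic methanolysis would risk the 2,3-epoxide); no stereocentre is touched.

## Compound list

1 | allyl acetoacetate | CC(=O)CC(=O)OCC=C | starting material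
2 | prenyl bromide (1-bromo-3-methylbut-2-ene) | CC(C)=CCBr | starting material
3 | allyl 7-methyl-3-oxooct-6-enoate | CC(C)=CCCC(=O)CC(=O)OCC=C | intermediate
4 | allyl (3S)-3-bromo-2,2-dimethyl-6-oxocyclohexane-1-carboxylate | C=CCOC(=O)C1C(=O)CC[C@H](Br)C1(C)C | intermediate
5 | formaldehyde | C=O | starting material
6 | (3S)-3-bromo-2,2-dimethyl-6-oxocyclohexane-1-carboxylic acid | OC(=O)C1C(=O)CC[C@H](Br)C1(C)C | intermediate
7 | (3S)-3-bromo-2,2-dimethyl-1-(morpholin-4-ylmethyl)-6-oxocyclohexane-1-carboxylic acid | OC(=O)C1(CN2CCOCC2)C(=O)CC[C@H](Br)C1(C)C | intermediate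
8 | (4S)-4-bromo-3,3-dimethyl-2-methylidenecyclohexan-1-one | C=C1C(=O)CC[C@H](Br)C1(C)C | intermediate
9 | 3-(trimethylsilyl)prop-2-yn-1-ol | C[Si](C)(C)C#CCO | starting material
10 | methylmagnesium chloride | C[Mg]Cl | starting material
11 | (E)-2-methyl-3-(trimethylsilyl)prop-2-en-1-ol | C[Si](C)(C)/C=C(\C)CO | intermediate
12 | (E)-2-methyl-3-(trimethylsilyl)prop-2-enal | C[Si](C)(C)/C=C(\C)C=O | intermediate
13 | methyltriphenylphosphonium bromide | C[P+](c1ccccc1)(c1ccccc1)c1ccccc1.[Br-] | starting material
14 | (E)-trimethyl(2-methylbuta-1,3-dien-1-yl)silane | C[Si](C)(C)/C=C(\C)C=C | intermediate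
15 | (6S,10S)-10-bromo-2-(trimethylsilyl)chamigr-3-en-7-one (C2 epimers) | O=C1CC[C@H](Br)C(C)(C)[C@@]12CC=C(C)C([Si](C)(C)C)C2 | intermediate
16 | (6S,10S)-10-bromochamigr-2-en-7-one | O=C1CC[C@H](Br)C(C)(C)[C@@]12CCC(C)=CC2 | intermediate
17 | methyllithium | [Li]C | starting material
18 | (6S,7S,10S)-10-bromochamigr-2-en-7-ol | C[C@]1(O)CC[C@H](Br)C(C)(C)[C@@]12CCC(C)=CC2 | intermediate
19 | (2R,3R,6S,7S,10S)-2,10-dibromo-3,7-epoxychamigrane | C[C@]13CC[C@H](Br)C(C)(C)[C@@]12CC[C@@](C)(O3)[C@H](Br)C2 | intermediate
20 | (2R,3R,6R,10S)-2,10-dibromochamigr-7-en-3-yl acetate | CC1=CC[C@H](Br)C(C)(C)[C@@]12CC[C@@](C)(OC(C)=O)[C@H](Br)C2 | intermediate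
21 | (2R,3R,6R,10S)-2,10-dibromochamigr-7-en-3-ol | CC1=CC[C@H](Br)C(C)(C)[C@@]12CC[C@@](C)(O)[C@H](Br)C2 | target

## Step count and risks

Total steps: 12. Longest linear sequence: 9 (steps 1, 2, 3, 7, 8, 9, 10, 11, 12; the diene branch 4, 5, 6 joins at step 7 and is equally long).

Steps most likely to fail:

Step 2 (proposed new method). Bromine transfer may occur without effective face discrimination, or the enol may cyclise through oxygen (cyclic enol ether) instead of carbon. The fallback uses known chemistry and sets out from 3. Racemic brominative carbocyclisation with 2,4,4,6-tetrabromocyclohexa-2,5-dienone in MeNO2 gives racemic allyl 3-bromo-2,2-dimethyl-6-oxocyclohexane-1-carboxylate F1. Condensation with (S)-1-phenylethylamine (cat. AcOH, toluene, molecular sieves) gives the diastereomeric enamino esters. The one with the S bromide, allyl (5S)-5-bromo-6,6-dimethyl-2-{[(1S)-1-phenylethyl]amino}cyclohex-1-ene-1-carboxylate F2, is separated by crystallisation or chromatography and hydrolysed with aqueous oxalic acid in THF. The fallback comes back to the route at 4.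

Step 10 (key step). Capture of the bromonium by the tethered hydroxyl needs a boat in ring B and keeps a syn-diaxial C7/C11 methyl pair, so it may be slower than allylic proton loss or intermolecular capture; acid may also catalyse bromine-free cyclisation to the 3,7-ether. The fallback sets out from 18 and replaces Br+ by a reversible, softer electrophile. Alkoxymercuration with Hg(OCOCF3)2 in MeNO2 at −20 °C, followed by aqueous KBr, gives by thermodynamically driven anti, Markovnikov addition the organomercurial (2R,3R,6S,7S,10S)-10-bromo-2-(bromomercurio)-3,7-epoxychamigrane F3. Bromodemercuration with Br2 in pyridine in the dark (SE2, retention at C2) then comes back to the route at 19.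

Step 9. Facial selectivity at C7 may be poor or reversed, so that the 7R epimer, which cannot bridge, predominates; incomplete formation of the cerium reagent would also allow enolisation towards C8 and loss of bromide by 1,3-elimination. The fallback sets out from 16 and uses the ketone oxygen itself as the tethered nucleophile, which makes the C7 configuration irrelevant. NBS in CH2Cl2 at −20 °C, then MeOH and 2,6-lutidine, gives through the bridged oxocarbenium ion the bromo ketal 2,10-dibromo-7-methoxy-14-nor-3,7-epoxychamigrane F4 (bromoketalisation). Me3Al in CH2Cl2 (−78 → 0 °C) then exchanges methoxy for methyl at the ketal carbon. This comes back to the route at 19; any (2R,3R,6S,7R,10S)-2,10-dibromo-3,7-epoxychamigrane F5 formed alongside converges on 20, because step 11 makes C7 trigonal.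

Further compounds

F1 | step 2 | allyl 3-bromo-2,2-dimethyl-6-oxocyclohexane-1-carboxylate (racemic) | C=CCOC(=O)C1C(=O)CCC(Br)C1(C)C
F2 | step 2 | allyl (5S)-5-bromo-6,6-dimethyl-2-{[(1S)-1-phenylethyl]amino}cyclohex-1-ene-1-carboxylate | C=CCOC(=O)C1=C(N[C@@H](C)c2ccccc2)CC[C@H](Br)C1(C)C
F3 | step 10 | (2R,3R,6S,7S,10S)-10-bromo-2-(bromomercurio)-3,7-epoxychamigrane | C[C@]13CC[C@H](Br)C(C)(C)[C@@]12CC[C@@](C)(O3)[C@H]([Hg]Br)C2
F4 | step 9 | 2,10-dibromo-7-methoxy-14-nor-3,7-epoxychamigrane | COC13CC[C@H](Br)C(C)(C)[C@@]12CC[C@@](C)(O3)[C@H](Br)C2
F5 | step 9 | (2R,3R,6S,7R,10S)-2,10-dibromo-3,7-epoxychamigrane | C[C@@]13CC[C@H](Br)C(C)(C)[C@@]12CC[C@@](C)(O3)[C@H](Br)C2
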